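## The problem

Target 21 is a germacrane-type ten-membered carbocycle with no second carbocycle to stiffen it. The ring is numbered here, and in every ring compound below, as C1 (CH–iPr), C2=C3 (E alkene), C4 (C(Me)OH), C5–C7 (three CH2), C8 (oxirane C–Me), C9 (oxirane CH) and C10 (CH–O–acyl). It carries five stereocentres. C8, C9 and C10 are contiguous and can control one another, and C1 is allylic and adjacent to C10. C4 is a tertiary carbinol, 1,5-related to C8 across the flexible C5–C7 chain, and cannot be set from the other centres by ordinary induction. A synthesis has to close a strained medium ring that holds an E alkene, place a cis-fused trisubstituted oxirane cis to the C10 oxygen, and acylate a hindered secondary alcohol beside a free tertiary one. The sensitive groups are the oxirane (acid would let the C4 hydroxyl attack C8 across the ring), the tertiary allylic alcohol (ionisation), and the aryl ester with its free phenol (strong base and nucleophiles). The enabling feature is a hidden symmetry. If the oxirane oxygen is shifted in thought from C8–C9 to C9–C10, C8 becomes a tertiary carbinol next to C9–C10, the mirror image of the C4/C2=C3 half. Removing that oxygen leaves dienediol 14, in which C4 and C8 have opposite configuration and C1 and C6 lie on a mirror plane. The absolute configuration of all five centres can therefore come from a single epoxidation that selects one of two enantiotopic alkenes of a meso compound.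

## Retrosynthesis

**Ester.** The C10–O acyl bond is cut first: 21 comes from silyl ether 20, and 20 from alcohol 16 and acid 19 (one step from 17). Carrying the ester through earlier steps would expose it to the base of the oxirane migration and to peroxide. At the end, only the secondary C10 hydroxyl of 16 is acylable, so no protecting group is needed on the ring. The forward reaction must acylate a hindered secondary alcohol under non-acidic conditions.

**Oxirane migration.** 16 is traced to epoxy diol 15 by a retro-Payne shift: the C8–O oxirane bond is cut and the C10 oxygen is closed onto C9. The Payne route inverts C9 and gives the required cis arrangement of the oxirane and the C10 oxygen. The shift is downhill: it trades a trans-disubstituted oxirane and a tertiary alkoxide for a cis-fused trisubstituted oxirane and a secondary alkoxide. The forward reaction needs the C8 alkoxide anti-periplanar to the C9–O bond within the ring.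

**Key cut.** 15 is traced to meso dienediol 14 by removing the C9–O and C10–O bonds. The alternative of building C4 and C8 from two separately made enantiomeric pieces is avoided. 14 is achiral, so everything before it can be made from achiral materials in two-directional fashion. The forward reaction asks one chiral catalyst to choose one half, one face, and to stop after one oxygen transfer.

**Carbinols.** Each tertiary allylic alcohol unit of 14 is traced to a trans trisubstituted oxirane (bis-epoxide 11) and then to an E trisubstituted alkene (diene 10). Methyl addition to a ring bis-enone or a singlet-oxygen ene reaction would be less defined in regio- and stereochemistry. The oxirane route fixes the C4–O and C8–O bonds at the epoxidation stage, and the later selenoxide elimination has only one direction open. 10 is a hydrocarbon with no stereocentre. The forward epoxidation must attack same-sense faces of both alkenes, on a defined side relative to the isopropyl group. Only ring conformation can supply this, and it is the main stereochemical burden of the plan outside the key step.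

**Ring.** 10 is traced to tris-sulfone 9, then to open-chain chloride 8, then to dichloride 6 and isobutyl phenyl sulfone 7. The bonds cut are C1–C2 and C1–C10. C1 is the only sp3 carbon flanked by two allylic methylenes, so a one-carbon nucleophile that already carries the isopropyl group can be allylated twice. Both E alkenes are preformed in the chain, which a ring-closing olefination would not guarantee. The forward reaction is a high-dilution intramolecular sulfone alkylation to a strained ring, followed by removal of three sulfonyl groups.

**Chain.** 6 is traced through diol 4 and diacetate 3 to bis(phenylsulfonyl)methane 1 and two molecules of chloro acetate 2, cutting C5–C6 and C6–C7. Compound 1 serves as C6 and is acidic enough for mild double alkylation. Compound 2 supplies C2–C5 with the E geometry built in and with its two ends differentiated as chloride and acetate. The forward steps are standard alkylation and functional-group exchange.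

## Roads not taken

**Alternative 1:** Propyne A3 is stitched between C7 and C10. The cuts are C7–C8 and C9–C10. In the forward key step the alkylmagnesium reagent A2 (C3–C7) is converted into an alkylcopper, which adds syn across A3. The resulting Z-alkenylcopper is acylated by acid chloride A4 under zerovalent palladium catalysis to give Z-enone A1.
- Merits: the trisubstituted C8=C9 geometry is set stereospecifically, and C4 and C1 arrive in small building blocks made by well-understood acyclic chemistry. In this respect the road is better than the chosen plan, which relies on ring conformation for the C1/C4/C8 relationship.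
- Weak points for this target: A2 and A4 each need their own asymmetric synthesis. The ring must still be closed with an E C2=C3 alkene. The C10 ketone must be reduced with control from C1. The oxirane must then be placed on the correct face.
- Comparison: the chosen plan sets against this a much shorter sequence, one catalytic asymmetric step, and the Payne shift, which gives the required oxirane by mechanism.

**Alternative 2:** The cut is the transannular C3–C8 bond of the cis-fused octalin mesylate A6. In one flask, hydroboration of C1=C2 and alkoxide addition give a C2 borate, which fragments. C3–C8 breaks, the mesylate leaves C9, and the ten-membered diene A5 appears with E C2=C3 and Z C8=C9.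
- Merits: no high-dilution ring closure is needed, the alkene geometries follow from decalin stereochemistry, and C1 is set by the syn hydroboration. In ring formation this road is more secure than the sulfone alkylation of the chosen plan.
- Weak points: A6 needs five stereocentres in enantiopure form, three of which are destroyed in the fragmentation. The C4 tertiary ether sits next to the ring fusion. The later C8–C9 epoxidation again has to run on the correct face.
- Comparison: the chosen plan has a less certain ring closure but no stereochemical overhead, since its precursor 10 has no stereocentre.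

**Alternative 3:** The cuts are C5–C6 and C6–C7, with C6 as the carbon of silyl dithiane A10. Lithiated A10 opens epoxide A8 at C5, a polar additive triggers the [1,4]-Brook shift of silicon to the C4 oxygen, and the new anion opens the enantiomeric epoxide A9 at C7. The product is A7.
- Merits: two C–C bonds form in one flask. The C4 and C8 oxygens come out differentiated (silyl ether and free hydroxyl). Their relative configuration is fixed by reagent control in A8 and A9. In this last respect the road is better than the ring-controlled bis-epoxidation of the chosen plan.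
- Weak points: A7 is only the C3–C9 chain. C1, C2, C10, the ring, the E alkene, the C1 centre and the oxirane are all still to come. The dithiane must be reduced to CH2. A8 and A9 need two separate asymmetric preparations.
- Comparison: the chosen plan reaches the complete ring skeleton before any chirality is introduced and then needs a single asymmetric operation.

Key step: step 9

Assumption: the facial preference of the tungsten–bishydroxamic acid catalyst on 14 is taken to follow that known for simpler tertiary allylic alcohols; the ligand is used as the enantiomer that delivers oxygen to the C9=C10 half.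

## Route

Step 1
Reactants: 1 bis(phenylsulfonyl)methane; 2 (E)-4-chloro-3-methylbut-2-en-1-yl acetate (2.2 equiv)
Product: 3 (2E,7E)-3,7-dimethyl-5,5-bis(phenylsulfonyl)nona-2,7-diene-1,9-diyl diacetate
Conditions: NaH (2.2 equiv), Bu4NI (cat.), DMF, 0 °C → rt
Reagents that add atoms: none
Why: Double SN2 alkylation of the doubly stabilised carbanion of 1 at the primary allylic chloride of 2 forms C5–C6 and C6–C7; the allylic acetate is inert without a metal catalyst and the E geometry is not touched.

Step 2
Reactants: 3 (2E,7E)-3,7-dimethyl-5,5-bis(phenylsulfonyl)nona-2,7-diene-1,9-diyl diacetate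
Product: 4 (2E,7E)-3,7-dimethyl-5,5-bis(phenylsulfonyl)nona-2,7-diene-1,9-diol
Conditions: K2CO3 (cat.), MeOH, rt
Reagents that add atoms: none
Why: Base-catalysed transesterification with methanol frees both primary allylic alcohols; the bis-sulfone carbon has no hydrogen and the mild carbonate should not cause loss of sulfinate.

Step 3
Reactants: 4 (2E,7E)-3,7-dimethyl-5,5-bis(phenylsulfonyl)nona-2,7-diene-1,9-diol
Product: 6 (2E,7E)-1,9-dichloro-3,7-dimethyl-5,5-bis(phenylsulfonyl)nona-2,7-diene, via bis-mesylate 5 (not isolated)
Conditions: MsCl, LiCl, 2,4,6-collidine, DMF, 0 °C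
Reagents that add atoms: lithium chloride, [Li+].[Cl-]; methanesulfonyl chloride, CS(=O)(=O)Cl (mesyl groups in 5 only, its chloride can also end in 6)
Why: Mesylation and in situ chloride displacement (SN2 at the primary allylic carbon, no allylic transposition under these conditions) give the bis-allylic chloride with both E alkenes unchanged.

Step 4
Reactants: 6 (2E,7E)-1,9-dichloro-3,7-dimethyl-5,5-bis(phenylsulfonyl)nona-2,7-diene (3 equiv, excess recovered); 7 isobutyl phenyl sulfone
Product: 8 (2E,7E)-1-chloro-3,7,11-trimethyl-5,5,10-tris(phenylsulfonyl)dodeca-2,7-diene (racemic at C10 of the chain)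
Conditions: 7, n-BuLi, THF, −78 °C; then 6, THF, −78 → −20 °C
Reagents that add atoms: none
Why: Alkylation of the α-lithio sulfone at one allylic chloride (SN2) forms C1–C2; the excess of symmetric 6 suppresses double substitution, and the new sulfone-bearing centre is erased in step 5.

Step 5
Reactants: 8 (2E,7E)-1-chloro-3,7,11-trimethyl-5,5,10-tris(phenylsulfonyl)dodeca-2,7-diene
Product: 9 (3E,8E)-1-isopropyl-4,8-dimethyl-1,6,6-tris(phenylsulfonyl)cyclodeca-3,8-diene
Conditions: LiN(iPr)2 (1.2 equiv), THF, −78 → 0 °C, 0.002 M
Reagents that add atoms: none
Why: Intramolecular alkylation of the tertiary α-sulfonyl carbanion at the remaining allylic chloride closes the ten-membered ring (C1–C10), a ring closure type established for medium- and large-ring terpenoids; the geminal bis-sulfone at C6 helps folding and SN2 at the unhindered CH2Cl keeps both alkenes E.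

Step 6
Reactants: 9 (3E,8E)-1-isopropyl-4,8-dimethyl-1,6,6-tris(phenylsulfonyl)cyclodeca-3,8-diene
Product: 10 (3E,8E)-1-isopropyl-4,8-dimethylcyclodeca-3,8-diene
Conditions: Na(Hg) (6%), Na2HPO4, MeOH/THF, −20 °C → rt
Reagents that add atoms: none
Why: Reductive desulfonylation by electron transfer removes all three sulfonyl groups; every radical or anion that forms (C1, C6) is homoallylic, so the E alkenes cannot shift, and C1 is not a stereocentre in 10 (mirror plane through C1 and C6).

Step 7
Reactants: 10 (3E,8E)-1-isopropyl-4,8-dimethylcyclodeca-3,8-diene
Product: 11 meso (1r,3R,4R,8S,9S)-3,4:8,9-diepoxy-1-isopropyl-4,8-dimethylcyclodecane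
Conditions: dimethyldioxirane (2.2 equiv), acetone/CH2Cl2, −40 → 0 °C
Reagents that add atoms: dimethyldioxirane, CC1(C)OO1
Why: Peripheral epoxidation of a medium-ring diene: in the chair-like conformer with staggered C2–C1–C10 and C5–C6–C7 bridges both E alkenes turn mirror-related faces outward, the two vinylic methyls lie on one ring face and the isopropyl group takes the position anti to C3 and C9 on that same face, so attack from outside on each alkene should give the meso trans,trans-bis-epoxide with the (1r,3R,4R,8S,9S) relative configuration. The neutral dioxirane avoids acid-triggered transannular cyclisation.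

Step 8
Reactants: 11 meso (1r,3R,4R,8S,9S)-3,4:8,9-diepoxy-1-isopropyl-4,8-dimethylcyclodecane
Product: 14 meso (1r,2E,4R,8S,9E)-1-isopropyl-4,8-dimethylcyclodeca-2,9-diene-4,8-diol, via bis-selenide 12 (not isolated), via bis-selenoxide 13 (not isolated)
Conditions: (PhSe)2, NaBH4, EtOH, rt → reflux; then THF, pyridine, 30% aq H2O2, 0 °C → rt
Reagents that add atoms: none
Why: Epoxide-to-allylic-alcohol transposition: the selenolate opens each oxirane by SN2 at the secondary carbon (C3, C9), leaving the C4–O and C8–O bonds and their configuration intact. The selenoxides can eliminate syn only towards C2 and C10 because C4 and C8 bear no hydrogen, and syn eliminations in ten-membered rings favour E alkenes.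

Step 9
Reactants: 14 meso (1r,2E,4R,8S,9E)-1-isopropyl-4,8-dimethylcyclodeca-2,9-diene-4,8-diol
Product: 15 (1S,2E,4R,8S,9S,10R)-9,10-epoxy-1-isopropyl-4,8-dimethylcyclodec-2-ene-4,8-diol
Conditions: WO2(acac)2 (5 mol %), trans-cyclohexane-1,2-diamine-derived bishydroxamic acid ligand (6 mol %; enantiomer chosen for the (9S,10R)-oxirane), 30% aq H2O2 (1.2 equiv), NaCl, CH2Cl2, rt
Reagents that add atoms: hydrogen peroxide, OO
Why: Ligand exchange on WO2(acac)2 gives a chiral hexavalent tungsten bishydroxamate, which H2O2 turns into a peroxo complex; a tertiary alkoxide of 14 binds to tungsten and the peroxo oxygen is passed within the complex to the neighbouring E alkene. The closest known reaction type is the tungsten–bishydroxamic acid asymmetric epoxidation of tertiary allylic alcohols with aqueous H2O2, together with the desymmetrisation of meso dialkenyl carbinols by related hydroxamate catalysts. The oxirane ring is closed by concerted syn transfer of one oxygen atom to both alkene carbons (a [2+1] addition that forms C9–O and C10–O together), so the E geometry is kept as a trans oxirane. C9 and C10 are set by the alkene face the catalyst chooses, and their relation to C8 by the substrate: the ring bond C8–C7 must lie on the inner face of the alkene, which puts the C8 hydroxyl, not the methyl group, on the outer face, so oxygen arrives syn to it and gives (8S,9S,10R). Group selectivity is needed between the enantiotopic halves; because they are mirror images, the outer face that the catalyst prefers is offered only by the C8–OH/C9=C10 half, while in the C4–OH/C2=C3 half the same face sense is the blocked inner one. Mono-epoxidation is secured by limiting H2O2 and by the fact that the minor enantiomer still carries a matched alkene and should be consumed faster to a bis-epoxide, which raises the enantiomeric purity of 15. C1 and C4 are not touched, so all five stereocentres of the target are fixed in absolute terms in this step.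

Step 10
Reactants: 15 (1S,2E,4R,8S,9S,10R)-9,10-epoxy-1-isopropyl-4,8-dimethylcyclodec-2-ene-4,8-diol
Product: 16 (1S,2E,4R,8S,9R,10R)-8,9-epoxy-1-isopropyl-4,8-dimethylcyclodec-2-ene-4,10-diol
Conditions: KOtBu (0.2 equiv), tBuOH/THF, rt
Reagents that add atoms: none
Why: Payne rearrangement: the C8 alkoxide attacks C9 anti to the C9–O bond (intramolecular SN2, inversion at C9, retention at C8 and C10), which gives the cis-fused C8–C9 oxirane cis to the freed C10 hydroxyl. The equilibrium should lie on the side of the more substituted, less strained oxirane and the secondary alkoxide.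

Step 11
Reactants: 17 4-hydroxybenzoic acid
Product: 19 4-(tert-butyldimethylsilyloxy)benzoic acid, via silyl ester 18 (not isolated)
Conditions: TBSCl (2.2 equiv), imidazole, DMF, rt; then AcOH/THF/H2O, rt
Reagents that add atoms: tert-butyldimethylsilyl chloride, CC(C)(C)[Si](C)(C)Cl
Why: Exhaustive silylation followed by selective hydrolysis of the labile silyl ester; the aryl silyl ether survives mild aqueous acid.

Step 12
Reactants: 16 (1S,2E,4R,8S,9R,10R)-8,9-epoxy-1-isopropyl-4,8-dimethylcyclodec-2-ene-4,10-diol; 19 4-(tert-butyldimethylsilyloxy)benzoic acid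
Product: 20 (1S,2E,4R,8S,9R,10R)-8,9-epoxy-4-hydroxy-1-isopropyl-4,8-dimethylcyclodec-2-en-10-yl 4-(tert-butyldimethylsilyloxy)benzoate
Conditions: EDC·HCl, DMAP, CH2Cl2, rt
Reagents that add atoms: none
Why: Steglich esterification acylates the secondary C10 hydroxyl with retention; the tertiary C4 hydroxyl is too hindered to react and the non-acidic medium spares the oxirane.

Step 13
Reactants: 20 (1S,2E,4R,8S,9R,10R)-8,9-epoxy-4-hydroxy-1-isopropyl-4,8-dimethylcyclodec-2-en-10-yl 4-(tert-butyldimethylsilyloxy)benzoate
Product: 21 (1S,2E,4R,8S,9R,10R)-8,9-epoxy-4-hydroxy-1-isopropyl-4,8-dimethylcyclodec-2-en-10-yl 4-hydroxybenzoate (target)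
Conditions: Bu4NF, AcOH, THF, 0 °C
Reagents that add atoms: none
Why: Fluoride cleaves the aryl silyl ether rapidly; the acetic acid buffer protonates the phenoxide so that ester and oxirane are not attacked.

## Compound list

1 | bis(phenylsulfonyl)methane | O=S(=O)(CS(=O)(=O)c1ccccc1)c1ccccc1 | starting material
2 | (E)-4-chloro-3-methylbut-2-en-1-yl acetate | CC(=O)OC/C=C(\C)CCl | starting material
3 | (2E,7E)-3,7-dimethyl-5,5-bis(phenylsulfonyl)nona-2,7-diene-1,9-diyl diacetate | CC(=O)OC/C=C(\C)CC(C/C(C)=C/COC(C)=O)(S(=O)(=O)c1ccccc1)S(=O)(=O)c1ccccc1 | intermediate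
4 | (2E,7E)-3,7-dimethyl-5,5-bis(phenylsulfonyl)nona-2,7-diene-1,9-diol | OC/C=C(\C)CC(C/C(C)=C/CO)(S(=O)(=O)c1ccccc1)S(=O)(=O)c1ccccc1 | intermediate
5 | (2E,7E)-3,7-dimethyl-5,5-bis(phenylsulfonyl)nona-2,7-diene-1,9-diyl dimethanesulfonate | CS(=O)(=O)OC/C=C(\C)CC(C/C(C)=C/COS(C)(=O)=O)(S(=O)(=O)c1ccccc1)S(=O)(=O)c1ccccc1 | intermediate
6 | (2E,7E)-1,9-dichloro-3,7-dimethyl-5,5-bis(phenylsulfonyl)nona-2,7-diene | ClC/C=C(\C)CC(C/C(C)=C/CCl)(S(=O)(=O)c1ccccc1)S(=O)(=O)c1ccccc1 | intermediate
7 | isobutyl phenyl sulfone | CC(C)CS(=O)(=O)c1ccccc1 | starting material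
8 | (2E,7E)-1-chloro-3,7,11-trimethyl-5,5,10-tris(phenylsulfonyl)dodeca-2,7-diene (racemic) | CC(C)C(C/C=C(\C)CC(C/C(C)=C/CCl)(S(=O)(=O)c1ccccc1)S(=O)(=O)c1ccccc1)S(=O)(=O)c1ccccc1 | intermediate
9 | (3E,8E)-1-isopropyl-4,8-dimethyl-1,6,6-tris(phenylsulfonyl)cyclodeca-3,8-diene | CC(C)C1(S(=O)(=O)c2ccccc2)C/C=C(C)/CC(S(=O)(=O)c2ccccc2)(S(=O)(=O)c2ccccc2)C/C(C)=C/C1 | intermediate
10 | (3E,8E)-1-isopropyl-4,8-dimethylcyclodeca-3,8-diene | CC(C)C1C/C=C(C)/CCC/C(C)=C/C1 | intermediate
11 | meso (1r,3R,4R,8S,9S)-3,4:8,9-diepoxy-1-isopropyl-4,8-dimethylcyclodecane | CC(C)[C@H]1C[C@H]2O[C@]2(C)CCC[C@]3(C)O[C@H]3C1 | intermediate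
12 | meso (1s,3S,4R,8S,9R)-1-isopropyl-4,8-dimethyl-3,9-bis(phenylselanyl)cyclodecane-4,8-diol | CC(C)[C@H]1C[C@H]([Se]c2ccccc2)[C@](C)(O)CCC[C@](C)(O)[C@H]([Se]c2ccccc2)C1 | intermediate
13 | bis-selenoxide of 12, 3,9-bis(phenylseleninyl) compound (mixture at selenium) | CC(C)[C@H]1C[C@H]([Se](=O)c2ccccc2)[C@](C)(O)CCC[C@](C)(O)[C@H]([Se](=O)c2ccccc2)C1 | intermediate
14 | meso (1r,2E,4R,8S,9E)-1-isopropyl-4,8-dimethylcyclodeca-2,9-diene-4,8-diol | C1CC[C@](C)(O)/C=C/[C@@H](C(C)C)/C=C/[C@]1(C)O | intermediate
15 | (1S,2E,4R,8S,9S,10R)-9,10-epoxy-1-isopropyl-4,8-dimethylcyclodec-2-ene-4,8-diol | C1CC[C@](C)(O)[C@H]2O[C@@H]2[C@@H](C(C)C)/C=C/[C@]1(C)O | intermediate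
16 | (1S,2E,4R,8S,9R,10R)-8,9-epoxy-1-isopropyl-4,8-dimethylcyclodec-2-ene-4,10-diol | CC(C)[C@H]1/C=C/[C@](C)(O)CCC[C@]2(C)O[C@@H]2[C@@H]1O | intermediate
17 | 4-hydroxybenzoic acid | OC(=O)c1ccc(O)cc1 | starting material
18 | tert-butyldimethylsilyl 4-(tert-butyldimethylsilyloxy)benzoate | CC(C)(C)[Si](C)(C)OC(=O)c1ccc(O[Si](C)(C)C(C)(C)C)cc1 | intermediate
19 | 4-(tert-butyldimethylsilyloxy)benzoic acid | CC(C)(C)[Si](C)(C)Oc1ccc(cc1)C(O)=O | intermediate
20 | (1S,2E,4R,8S,9R,10R)-8,9-epoxy-4-hydroxy-1-isopropyl-4,8-dimethylcyclodec-2-en-10-yl 4-(tert-butyldimethylsilyloxy)benzoate | CC(C)[C@H]1/C=C/[C@](C)(O)CCC[C@]2(C)O[C@@H]2[C@@H]1OC(=O)c1ccc(O[Si](C)(C)C(C)(C)C)cc1 | intermediate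
21 | (1S,2E,4R,8S,9R,10R)-8,9-epoxy-4-hydroxy-1-isopropyl-4,8-dimethylcyclodec-2-en-10-yl 4-hydroxybenzoate | CC(C)[C@H]1/C=C/[C@](C)(O)CCC[C@]2(C)O[C@@H]2[C@@H]1OC(=O)c1ccc(O)cc1 | target

## Step count and least certain steps

Total: 13 steps. Longest linear sequence: 12 steps (steps 1–10, 12 and 13); step 11 is a one-step side branch.

**Step 9 (key step).** The most likely failure is poor group and face selectivity on the macrocycle. Reaction through the rotamer that puts the C8 (or C4) methyl on the outer face would give the diastereomeric epoxy diol from the other half. The acidic peroxotungstate could also ionise a tertiary allylic alcohol. The fallback leaves metal-alkoxide direction and uses a Shi epoxidation, in which a chiral dioxirane is generated from a fructose-derived ketone (antipode chosen as needed) and KHSO5 in buffered MeCN/dimethoxymethane/water at 0 °C. It selects the outward face of one E alkene without binding the hydroxyl. It sets out from 14 and comes back to the route at 15, and makes no new compound.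

**Step 7.** The risk is insufficient or wrong facial selectivity. Epoxidation through a conformer with one alkene flipped would give the racemic bis-epoxide, and an isopropyl group in the other C1 position would give the C1-epimeric meso isomer. Acid traces could cause transannular cyclisation. The relative configuration of 11 should be secured by crystallography before going on. The fallback replaces reliance on selectivity by a separate-and-recycle loop. It sets out from 10. The bis-epoxides are separated, and the unwanted C1-epimeric meso bis-epoxide F1 and racemic bis-epoxide F2 are deoxygenated with retention of alkene geometry by the low-valent tungsten reagent from WCl6 and n-BuLi. The loop comes back to the route at 10, and the wanted isomer continues as 11.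

**Step 5.** The risk is oligomerisation instead of ring closure, and base-induced loss of sulfinate from the C6 bis-sulfone, since the ring formed is strained and the carbanion is hindered. The fallback reverses the order of bond formation so that the ring is closed by the soft, acidic bis-sulfone nucleophile. It sets out from 7.
- 2-Methyl-2-vinyloxirane F3 is opened with CuBr2 to (E)-4-bromo-2-methylbut-2-en-1-ol F4, which is silylated to bromide F5.
- 7 is alkylated with F5 (n-BuLi, THF) to sulfone F6, and again to the dialkylated sulfone F7.
- Fluoride gives diol F8, and PPh3/CCl4 gives dichloride F9.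
- F9 and 1 with Cs2CO3 in DMF at high dilution give, through the singly alkylated chloride F10, the macrocycle. The fallback comes back to the route at 9.

**Step 8.** The risk is slow or misdirected opening of the oxiranes, because the selenolate must approach C3 and C9 from the side facing the ring interior. An E/Z mixture in the elimination is also possible. The fallback avoids oxirane opening. It sets out from 10, which undergoes a Schenck ene reaction with singlet oxygen (tetraphenylporphyrin, O2, light, CH2Cl2, −30 °C) on the outer faces to give bis-hydroperoxide F11, reduced with PPh3. It comes back to the route at 14. Its own weak point is competing hydrogen abstraction from the methyl groups.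

**Step 10.** The risk is an incomplete shift if the ring cannot place the C8 alkoxide anti to the C9–O bond. Once the 8,9-oxirane exists, the C4 alkoxide may also attack C8 across the ring. The fallback traps the rearranged alkoxide as it forms. It sets out from 15, which is treated with NaH in THF in the presence of 1-[4-(tert-butyldimethylsilyloxy)benzoyl]imidazole F12 (from 19 and 1,1'-carbonyldiimidazole). The less hindered secondary alkoxide of the rearranged isomer is acylated and the equilibrium is drained. The fallback comes back to the route at 20.

## Further compounds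

F0 | step 9 | none | none
F1 | step 7 | meso (1s,3R,4R,8S,9S)-3,4:8,9-diepoxy-1-isopropyl-4,8-dimethylcyclodecane (C1 epimer of 11) | CC(C)[C@@H]1C[C@H]2O[C@]2(C)CCC[C@]3(C)O[C@H]3C1
F2 | step 7 | (3R*,4R*,8R*,9R*)-3,4:8,9-diepoxy-1-isopropyl-4,8-dimethylcyclodecane (racemic, one enantiomer drawn) | CC(C)C1C[C@H]2O[C@]2(C)CCC[C@@]3(C)O[C@@H]3C1
F3 | step 5 | 2-methyl-2-vinyloxirane (racemic) | CC1(CO1)C=C
F4 | step 5 | (E)-4-bromo-2-methylbut-2-en-1-ol | OC/C(C)=C/CBr
F5 | step 5 | (E)-(4-bromo-2-methylbut-2-enyloxy)(tert-butyl)dimethylsilane | CC(C)(C)[Si](C)(C)OC/C(C)=C/CBr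
F6 | step 5 | (E)-tert-butyldimethyl[2,6-dimethyl-5-(phenylsulfonyl)hept-2-enyloxy]silane (racemic) | CC(C)C(C/C=C(\C)CO[Si](C)(C)C(C)(C)C)S(=O)(=O)c1ccccc1
F7 | step 5 | (2E,7E)-1,9-bis(tert-butyldimethylsilyloxy)-5-isopropyl-2,8-dimethyl-5-(phenylsulfonyl)nona-2,7-diene | CC(C)C(C/C=C(\C)CO[Si](C)(C)C(C)(C)C)(C/C=C(\C)CO[Si](C)(C)C(C)(C)C)S(=O)(=O)c1ccccc1
F8 | step 5 | (2E,7E)-5-isopropyl-2,8-dimethyl-5-(phenylsulfonyl)nona-2,7-diene-1,9-diol | CC(C)C(C/C=C(\C)CO)(C/C=C(\C)CO)S(=O)(=O)c1ccccc1
F9 | step 5 | (2E,7E)-1,9-dichloro-5-isopropyl-2,8-dimethyl-5-(phenylsulfonyl)nona-2,7-diene | CC(C)C(C/C=C(\C)CCl)(C/C=C(\C)CCl)S(=O)(=O)c1ccccc1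
F10 | step 5 | (2E,7E)-1-chloro-5-isopropyl-2,8-dimethyl-5,10,10-tris(phenylsulfonyl)deca-2,7-diene (racemic) | CC(C)C(C/C=C(\C)CCl)(C/C=C(\C)CC(S(=O)(=O)c1ccccc1)S(=O)(=O)c1ccccc1)S(=O)(=O)c1ccccc1
F11 | step 8 | meso (1r,2E,4R,8S,9E)-4,8-dihydroperoxy-1-isopropyl-4,8-dimethylcyclodeca-2,9-diene | C1CC[C@](C)(OO)/C=C/[C@@H](C(C)C)/C=C/[C@]1(C)OO
F12 | step 10 | 1-[4-(tert-butyldimethylsilyloxy)benzoyl]imidazole | CC(C)(C)[Si](C)(C)Oc1ccc(cc1)C(=O)n1ccnc1
A1 | alternative 1 | (Z)-10-(tert-butyldimethylsilyloxy)-2-isopropyl-1-(4-methoxybenzyloxy)-5,9-dimethyl-9-(triethylsilyloxy)dec-4-en-3-one (Z-enone, C3 to C2) | CC(C)(C)[Si](C)(C)OC[C@](C)(O[Si](CC)(CC)CC)CCC/C(C)=C\C(=O)[C@@H](C(C)C)COCc1ccc(OC)cc1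
A2 | alternative 1 | [5-(tert-butyldimethylsilyloxy)-4-methyl-4-(triethylsilyloxy)pentyl]magnesium bromide (C3–C7 fragment) | CC(C)(C)[Si](C)(C)OC[C@](C)(O[Si](CC)(CC)CC)CCC[Mg]Br
A3 | alternative 1 | propyne | CC#C
A4 | alternative 1 | 2-[(4-methoxybenzyloxy)methyl]-3-methylbutanoyl chloride (C10, C1, C2 fragment) | ClC(=O)[C@@H](C(C)C)COCc1ccc(OC)cc1
A5 | alternative 2 | protected (2E,8Z)-cyclodecadiene: C4 4-methoxybenzyl ether, C10 tert-butyldimethylsilyl ether | CC(C)[C@H]1/C=C/[C@](C)(OCc2ccc(OC)cc2)CCC/C(C)=C\[C@@H]1O[Si](C)(C)C(C)(C)C
A6 | alternative 2 | cis-fused octalin mesylate with the C3–C8 bond, C1=C2 alkene, C9 mesylate, C10 silyl ether and C4 4-methoxybenzyl ether | CC(C)C1=C[C@H]2[C@](C)(OCc3ccc(OC)cc3)CCC[C@@]2(C)[C@@H](OS(C)(=O)=O)[C@@H]1O[Si](C)(C)C(C)(C)C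
A7 | alternative 3 | C3–C9 chain with C4 silyl ether, C8 hydroxyl and C6 dithiane | COc1ccc(COC[C@](C)(O[Si](C)(C)C(C)(C)C)CC2(SCCCS2)C[C@](C)(O)COCc2ccc(OC)cc2)cc1
A8 | alternative 3 | (R)-2-[(4-methoxybenzyloxy)methyl]-2-methyloxirane (becomes C3–C5) | COc1ccc(COC[C@@]2(C)CO2)cc1
A9 | alternative 3 | (S)-2-[(4-methoxybenzyloxy)methyl]-2-methyloxirane (becomes C7–C9) | COc1ccc(COC[C@]2(C)CO2)cc1
A10 | alternative 3 | 2-(tert-butyldimethylsilyl)-1,3-dithiane | CC(C)(C)[Si](C)(C)C1SCCCS1
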